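Everything rests on closing the central ring last. The 2-methylbutanoyl-bearing phloroglucinol is read as the Claisen product of a linear 3,5,7-triketo ester: its six carbons are chain C-1 to C-6, its three hydroxyl oxygens sit on C-1, C-3 and C-5, the acyl carbonyl is C-7, and the two benzylic carbons hang from C-2 and C-4. One magnesium methoxide treatment joins the C-6 methylene to ester carbon C-1 and aromatises. The precursor is methyl (8S)-2,4-bis(arylmethyl)-8-methyl-3,5,7-trioxodecanoate carrying both complete, benzyl-protected outer rings; the C-2/C-4 substituents make the competing aldol mode unable to aromatise. It is reached by double reductive alkylation of a 3-oxoglutarate half Weinreb amide and one enolate acylation.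

Key step: step 10

Remark: Ar denotes 2,6-bis(benzyloxy)-3-butanoyl-4-methoxy-5-methylphenyl. The four outer-ring hydroxyls are carried as benzyl ethers because the protected ring must survive electrophilic formylation, and the last step is then a neutral hydrogenolysis. Chain centres C-2 and C-4 are epimer mixtures, alkene geometry in the Knoevenagel intermediates of step 7 is undefined, and the ester-side methylene is assumed to condense first there (the order does not change the product).

Step 1
Reactants: 1 2,4,6-trihydroxytoluene; 2 butanoyl chloride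
Product: 3 1-(2,4,6-trihydroxy-3-methylphenyl)butan-1-one
Conditions: AlCl3 (3.5 equiv), PhNO2, rt → 60 °C; then ice/1 M HCl
Reagents that add atoms: none
Why: Friedel–Crafts acylation of the phloroglucinol nucleus, whose two free ring carbons are equivalent and whose first acyl group deactivates the ring against a second one.

Step 2
Reactants: 3 1-(2,4,6-trihydroxy-3-methylphenyl)butan-1-one
Product: 4 1-[4,6-bis(benzyloxy)-2-hydroxy-3-methylphenyl]butan-1-one
Conditions: BnBr (2.1 equiv), K2CO3 (2.2 equiv), DMF, rt
Reagents that add atoms: benzyl bromide (BrCc1ccccc1)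
Why: Williamson etherification in which the phenol para to the ketone and then the unhindered ortho phenol should react, while the phenol wedged between the ring methyl and the chelating carbonyl is the slowest and stays free.

Step 3
Reactants: 4 1-[4,6-bis(benzyloxy)-2-hydroxy-3-methylphenyl]butan-1-one
Product: 5 1-[4,6-bis(benzyloxy)-2-methoxy-3-methylphenyl]butan-1-one
Conditions: MeI (3 equiv), K2CO3 (2 equiv), DMF, 50 °C
Reagents that add atoms: iodomethane (CI)
Why: Williamson O-methylation of the remaining hydrogen-bonded phenol under more forcing conditions, with a base too weak to enolise the ketone.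

Step 4
Reactants: 5 1-[4,6-bis(benzyloxy)-2-methoxy-3-methylphenyl]butan-1-one
Product: 7 2,6-bis(benzyloxy)-3-butanoyl-4-methoxy-5-methylbenzaldehyde, via iminium salt 6 (not isolated)
Conditions: POCl3 (1.5 equiv), DMF, 0 °C → rt; then ice-water
Reagents that add atoms: N,N-dimethylformamide (CN(C)C=O); water (O)
Why: Vilsmeier–Haack formylation at the only free ring carbon, activated by two ortho benzyloxy groups and the para methoxy group, which should be attacked far faster than the hindered, out-of-plane ketone is haloformylated.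

Step 5
Reactants: 8 Meldrum's acid; 9 methyl 3-chloro-3-oxopropanoate
Product: 10 methyl 3-(2,2-dimethyl-4,6-dioxo-1,3-dioxan-5-ylidene)-3-hydroxypropanoate
Conditions: pyridine (2.2 equiv), CH2Cl2, 0 °C → rt; 1 M HCl wash
Reagents that add atoms: none
Why: C-acylation of Meldrum's acid by an acid chloride (Oikawa–Yonemitsu procedure), the product resting as its stable enol.

Step 6
Reactants: 10 methyl 3-(2,2-dimethyl-4,6-dioxo-1,3-dioxan-5-ylidene)-3-hydroxypropanoate
Product: 12 methyl 5-[methoxy(methyl)amino]-3,5-dioxopentanoate, via acylketene 11 (not isolated)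
Conditions: MeNHOMe·HCl (1.1 equiv), Et3N (1.1 equiv), MeCN, 80 °C
Reagents that add atoms: N,O-dimethylhydroxylamine hydrochloride (CNOC.Cl)
Why: Thermal cycloreversion of the acyl Meldrum's acid releases acetone and CO2 and the resulting acylketene is captured by the hydroxylamine N–H, the standard aminolysis route to β-keto amides.

Step 7
Reactants: 12 methyl 5-[methoxy(methyl)amino]-3,5-dioxopentanoate; 7 2,6-bis(benzyloxy)-3-butanoyl-4-methoxy-5-methylbenzaldehyde (2.1 equiv)
Product: 16 methyl 2,4-bis[(Ar)methyl]-5-[methoxy(methyl)amino]-3,5-dioxopentanoate (epimer mixture), via Knoevenagel adduct 13 (not isolated), via monoalkylated keto ester 14 (not isolated), via second Knoevenagel adduct 15 (not isolated)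
Conditions: L-proline (0.3 equiv), Hantzsch ester (2.3 equiv), EtOH–CH2Cl2, 40 °C
Reagents that add atoms: none
Why: Three-component reductive alkylation (amine-catalysed Knoevenagel condensation followed at once by Hantzsch-ester conjugate reduction), which can engage each CH2 of 12 only once and so should place exactly one arylmethyl group on C-2 and one on C-4, the two new centres forming as an epimer mixture that is erased in step 10.

Step 8
Reactants: 17 (S)-2-methylbutanoic acid
Product: 20 (S)-3-methylpentan-2-one, via lithium carboxylate 18 (not isolated), via dilithium gem-diolate 19 (not isolated)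
Conditions: MeLi (2.1 equiv), Et2O, 0 °C → rt; inverse quench into cold 1 M HCl; distil
Reagents that add atoms: methyllithium ([Li]C)
Why: Organolithium addition to a lithium carboxylate, which halts at the gem-diolate and gives the methyl ketone only on quench, and since neither carboxylate nor diolate is deprotonated at the α-carbon the S configuration of 17 should be carried over unchanged.

Step 9
Reactants: 16 methyl 2,4-bis[(Ar)methyl]-5-[methoxy(methyl)amino]-3,5-dioxopentanoate; 20 (S)-3-methylpentan-2-one (3 equiv)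
Product: 24 methyl (8S)-2,4-bis[(Ar)methyl]-8-methyl-3,5,7-trioxodecanoate (epimer mixture at C-2 and C-4), via ketone lithium enolate 21 (not isolated), via keto ester lithium enolate 22 (not isolated), via chelated tetrahedral adduct 23 (not isolated)
Conditions: 20, LDA (3.0 equiv), THF, −78 °C; add 16 pre-treated with LiHMDS (1.05 equiv), THF, −78 °C; −78 → −20 °C; aq NH4Cl; crude 24 used at once
Reagents that add atoms: none
Why: Claisen-type acylation of a kinetic ketone lithium enolate by a Weinreb amide, in which prior deprotonation parks the more acidic β-keto ester side of 16 as its enolate so that the amide carbonyl is the only electrophile, the N-methoxy chelate 23 prevents a second addition, and LDA at −78 °C removes a methyl proton of 20 and not the methine proton, so the S centre stays untouched.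

Step 10
Reactants: 24 methyl (8S)-2,4-bis[(Ar)methyl]-8-methyl-3,5,7-trioxodecanoate
Product: 26 (2S)-1-{3,5-bis[(Ar)methyl]-2,4,6-trihydroxyphenyl}-2-methylbutan-1-one (tetra-O-benzyl agrimol B), via cyclohexanetrione tautomer 25 (not isolated)
Conditions: Mg(OMe)2 (8 equiv), MeOH–THF, 60 °C; then cold 1 M HCl
Reagents that add atoms: none
Why: Magnesium methoxide converts the β-dicarbonyl units into chelated enolates; the unsubstituted C-6 carbon of the C-5/C-7 diketonate, the most acidic and least hindered carbanion, adds to the ester carbonyl C-1, methoxide leaves, and cyclohexanetrione 25 tautomerises to the arene, whose magnesium phenoxide makes the sequence irreversible. The closest known reaction type is the magnesium-alkoxide Claisen-mode (polyketide-type) cyclisation of 3,5,7-triketo esters, and of their 4-hydroxy-2-pyrone forms, to acylphloroglucinols. The ring C-1 to C-6 closes 6-exo-trig by acyl substitution. No stereocentre is created: the C-2/C-4 epimers converge on aromatisation, and the S centre at C-8 should survive because the C-7 ketone enolises toward the doubly activated C-6 and not toward the methine. Claisen over aldol is secured by the substrate itself: attack of C-2 on C-7 would give a quaternary C-2 that cannot dehydrate to an arene and so stays reversible, C-7 is shielded by the sec-butyl group, any pyrone from O-acylation is reopened by methoxide, and the outer ketones sit between two ortho substituents and meta to the benzylic carbon, out of reach of any unstrained ring. Chelation of all three dicarbonyl units as enolates also guards the chain against retro-Claisen cleavage by methoxide.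

Step 11
Reactants: 26 tetra-O-benzyl agrimol B
Product: 27 agrimol B
Conditions: H2 (1 atm), 10% Pd/C, EtOAc–MeOH, rt
Reagents that add atoms: none
Why: Catalytic hydrogenolysis of the four aryl benzyl ethers under neutral conditions, which should leave the hydrogen-bonded aryl ketones, the diarylmethane bridges and the S centre alone.

Compound list

1 | 2,4,6-trihydroxytoluene | Cc1c(O)cc(O)cc1O | starting material
2 | butanoyl chloride | CCCC(Cl)=O | starting material
3 | 1-(2,4,6-trihydroxy-3-methylphenyl)butan-1-one | CCCC(=O)c1c(O)cc(O)c(C)c1O | intermediate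
4 | 1-[4,6-bis(benzyloxy)-2-hydroxy-3-methylphenyl]butan-1-one | CCCC(=O)c1c(OCc2ccccc2)cc(OCc2ccccc2)c(C)c1O | intermediate
5 | 1-[4,6-bis(benzyloxy)-2-methoxy-3-methylphenyl]butan-1-one | CCCC(=O)c1c(OCc2ccccc2)cc(OCc2ccccc2)c(C)c1OC | intermediate
6 | N-{[2,6-bis(benzyloxy)-3-butanoyl-4-methoxy-5-methylphenyl]methylidene}-N-methylmethanaminium chloride (iminium salt) | CCCC(=O)c1c(OCc2ccccc2)c(C=[N+](C)C)c(OCc2ccccc2)c(C)c1OC.[Cl-] | intermediate (not isolated)
7 | 2,6-bis(benzyloxy)-3-butanoyl-4-methoxy-5-methylbenzaldehyde | CCCC(=O)c1c(OCc2ccccc2)c(C=O)c(OCc2ccccc2)c(C)c1OC | intermediate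
8 | Meldrum's acid (2,2-dimethyl-1,3-dioxane-4,6-dione) | CC1(C)OC(=O)CC(=O)O1 | starting material
9 | methyl 3-chloro-3-oxopropanoate | COC(=O)CC(Cl)=O | starting material
10 | methyl 3-(2,2-dimethyl-4,6-dioxo-1,3-dioxan-5-ylidene)-3-hydroxypropanoate | COC(=O)CC(O)=C1C(=O)OC(C)(C)OC1=O | intermediate
11 | methyl 3,5-dioxopent-4-enoate (acylketene) | COC(=O)CC(=O)C=C=O | intermediate (not isolated)
12 | methyl 5-[methoxy(methyl)amino]-3,5-dioxopentanoate | COC(=O)CC(=O)CC(=O)N(C)OC | intermediate
13 | methyl 2-[(Ar)methylidene]-5-[methoxy(methyl)amino]-3,5-dioxopentanoate, E/Z undefined | COC(=O)C(=Cc1c(OCc2ccccc2)c(C)c(OC)c(C(=O)CCC)c1OCc1ccccc1)C(=O)CC(=O)N(C)OC | intermediate (not isolated)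
14 | methyl 2-[(Ar)methyl]-5-[methoxy(methyl)amino]-3,5-dioxopentanoate, racemic at C-2 | COC(=O)C(Cc1c(OCc2ccccc2)c(C)c(OC)c(C(=O)CCC)c1OCc1ccccc1)C(=O)CC(=O)N(C)OC | intermediate (not isolated)
15 | methyl 2-[(Ar)methyl]-4-[(Ar)methylidene]-5-[methoxy(methyl)amino]-3,5-dioxopentanoate, E/Z undefined | COC(=O)C(Cc1c(OCc2ccccc2)c(C)c(OC)c(C(=O)CCC)c1OCc1ccccc1)C(=O)C(=Cc1c(OCc2ccccc2)c(C)c(OC)c(C(=O)CCC)c1OCc1ccccc1)C(=O)N(C)OC | intermediate (not isolated)
16 | methyl 2,4-bis[(Ar)methyl]-5-[methoxy(methyl)amino]-3,5-dioxopentanoate, epimer mixture at C-2 and C-4 | COC(=O)C(Cc1c(OCc2ccccc2)c(C)c(OC)c(C(=O)CCC)c1OCc1ccccc1)C(=O)C(Cc1c(OCc2ccccc2)c(C)c(OC)c(C(=O)CCC)c1OCc1ccccc1)C(=O)N(C)OC | intermediate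
17 | (S)-2-methylbutanoic acid | CC[C@H](C)C(=O)O | starting material
18 | lithium (S)-2-methylbutanoate | CC[C@H](C)C(=O)[O-].[Li+] | intermediate (not isolated)
19 | dilithium (3S)-3-methylpentane-2,2-diolate | CC[C@H](C)C(C)([O-])[O-].[Li+].[Li+] | intermediate (not isolated)
20 | (S)-3-methylpentan-2-one | CC[C@H](C)C(C)=O | intermediate
21 | lithium (3S)-3-methylpent-1-en-2-olate | CC[C@H](C)C(=C)[O-].[Li+] | intermediate (not isolated)
22 | lithium enolate of 16 on the ester side (C-2/C-3) | COC(=O)C(Cc1c(OCc2ccccc2)c(C)c(OC)c(C(=O)CCC)c1OCc1ccccc1)=C([O-])C(Cc1c(OCc2ccccc2)c(C)c(OC)c(C(=O)CCC)c1OCc1ccccc1)C(=O)N(C)OC.[Li+] | intermediate (not isolated)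
23 | dilithium adduct of 21 to the amide carbonyl of 22 (C-5 alkoxide bearing N(OMe)Me, 8S) | COC(=O)C(Cc1c(OCc2ccccc2)c(C)c(OC)c(C(=O)CCC)c1OCc1ccccc1)=C([O-])C(Cc1c(OCc2ccccc2)c(C)c(OC)c(C(=O)CCC)c1OCc1ccccc1)C([O-])(CC(=O)[C@@H](C)CC)N(C)OC.[Li+].[Li+] | intermediate (not isolated)
24 | methyl (8S)-2,4-bis[(Ar)methyl]-8-methyl-3,5,7-trioxodecanoate, epimer mixture at C-2 and C-4 | COC(=O)C(Cc1c(OCc2ccccc2)c(C)c(OC)c(C(=O)CCC)c1OCc1ccccc1)C(=O)C(Cc1c(OCc2ccccc2)c(C)c(OC)c(C(=O)CCC)c1OCc1ccccc1)C(=O)CC(=O)[C@@H](C)CC | intermediate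
25 | 2,4-bis[(Ar)methyl]-6-[(2S)-2-methylbutanoyl]cyclohexane-1,3,5-trione | O=C1C(Cc2c(OCc3ccccc3)c(C)c(OC)c(C(=O)CCC)c2OCc2ccccc2)C(=O)C(Cc2c(OCc3ccccc3)c(C)c(OC)c(C(=O)CCC)c2OCc2ccccc2)C(=O)C1C(=O)[C@@H](C)CC | intermediate (not isolated)
26 | (2S)-1-{3,5-bis[(Ar)methyl]-2,4,6-trihydroxyphenyl}-2-methylbutan-1-one (tetra-O-benzyl agrimol B) | CCCC(=O)c1c(OCc2ccccc2)c(Cc2c(O)c(Cc3c(OCc4ccccc4)c(C)c(OC)c(C(=O)CCC)c3OCc3ccccc3)c(O)c(C(=O)[C@@H](C)CC)c2O)c(OCc2ccccc2)c(C)c1OC | intermediate
27 | agrimol B, (2S)-1-{3,5-bis[(3-butanoyl-2,6-dihydroxy-4-methoxy-5-methylphenyl)methyl]-2,4,6-trihydroxyphenyl}-2-methylbutan-1-one | CCCC(=O)c1c(O)c(Cc2c(O)c(Cc3c(O)c(C)c(OC)c(C(=O)CCC)c3O)c(O)c(C(=O)[C@@H](C)CC)c2O)c(O)c(C)c1OC | target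

Total step count: 11. Longest linear sequence: 8 steps (1, 2, 3, 4, 7, 9, 10, 11).

Steps most likely to fail

Step 10. Methoxide-induced retro-Claisen fragmentation of the 2,4-disubstituted β-dicarbonyl chain, or arrest at the O-acylated pyrone, may outpace closure of C-6 onto C-1. The fallback gives up building the central ring and buys it instead. It sets out from 17 and 7: Friedel–Crafts acylation of commercial phloroglucinol with 17 (BF3·OEt2, 80 °C) would give (2S)-2-methyl-1-(2,4,6-trihydroxyphenyl)butan-1-one F1. Its two free ring carbons would then be benzylated reductively with two equivalents of 7 (L-proline, Hantzsch ester, EtOH–CH2Cl2: condensation to the quinone methide, then hydride transfer), which comes back to the route at 26.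

Step 9. Addition of the enolate to the hindered, α-branched amide carbonyl of an already anionic substrate may be so slow that proton transfer to the enolate and base-induced breakdown of the N-methoxy amide take over. The fallback sets out from 16 and brings the chiral acyl group in as an electrophile under non-basic conditions. Excess lithium enolate of allyl acetate (THF, −78 °C) adds to the amide of 16 to give 1-methyl 7-prop-2-en-1-yl 2,4-bis[(Ar)methyl]-3,5-dioxoheptanedioate F2. Its only unsubstituted active methylene is C-acylated as the magnesium enolate (MgCl2, pyridine, CH2Cl2, 0 °C) with (S)-2-methylbutanoyl chloride F3, made from 17 with oxalyl chloride, to give 1-methyl 7-prop-2-en-1-yl 2,4-bis[(Ar)methyl]-6-[(2S)-2-methylbutanoyl]-3,5-dioxoheptanedioate F4. Pd(PPh3)4 and morpholine (THF, rt) then remove the allyl ester with decarboxylation and come back to the route at 24.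

Step 7. The second Knoevenagel condensation with the di-ortho-substituted aldehyde may stall, leaving monoalkylated material to self-condense. The fallback replaces condensation by enolate alkylation and sets out from 7. NaBH4 (MeOH, 0 °C) reduces the aldehyde in preference to the hindered ketone to give 1-[2,4-bis(benzyloxy)-3-(hydroxymethyl)-6-methoxy-5-methylphenyl]butan-1-one F5. PBr3 (CH2Cl2, 0 °C) converts it into 1-[2,4-bis(benzyloxy)-3-(bromomethyl)-6-methoxy-5-methylphenyl]butan-1-one F6. Two equivalents of F6 alkylate 12 (K2CO3, acetone, rt), the second alkylation going to C-4 because quaternisation of C-2 by so hindered a halide is disfavoured; this comes back to the route at 16.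

Further compounds

F1 | step 10 | (2S)-2-methyl-1-(2,4,6-trihydroxyphenyl)butan-1-one | CC[C@H](C)C(=O)c1c(O)cc(O)cc1O
F2 | step 9 | 1-methyl 7-prop-2-en-1-yl 2,4-bis[(Ar)methyl]-3,5-dioxoheptanedioate | COC(=O)C(Cc1c(OCc2ccccc2)c(C)c(OC)c(C(=O)CCC)c1OCc1ccccc1)C(=O)C(Cc1c(OCc2ccccc2)c(C)c(OC)c(C(=O)CCC)c1OCc1ccccc1)C(=O)CC(=O)OCC=C
F3 | step 9 | (S)-2-methylbutanoyl chloride | CC[C@H](C)C(Cl)=O
F4 | step 9 | 1-methyl 7-prop-2-en-1-yl 2,4-bis[(Ar)methyl]-6-[(2S)-2-methylbutanoyl]-3,5-dioxoheptanedioate | COC(=O)C(Cc1c(OCc2ccccc2)c(C)c(OC)c(C(=O)CCC)c1OCc1ccccc1)C(=O)C(Cc1c(OCc2ccccc2)c(C)c(OC)c(C(=O)CCC)c1OCc1ccccc1)C(=O)C(C(=O)OCC=C)C(=O)[C@@H](C)CC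
F5 | step 7 | 1-[2,4-bis(benzyloxy)-3-(hydroxymethyl)-6-methoxy-5-methylphenyl]butan-1-one | CCCC(=O)c1c(OCc2ccccc2)c(CO)c(OCc2ccccc2)c(C)c1OC
F6 | step 7 | 1-[2,4-bis(benzyloxy)-3-(bromomethyl)-6-methoxy-5-methylphenyl]butan-1-one | CCCC(=O)c1c(OCc2ccccc2)c(CBr)c(OCc2ccccc2)c(C)c1OC
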